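All runs come from a simulation for substances that don't exist; scatter was added.

I start from the leftover: counting mono and bis adducts, the eta run's readings have spent 3.66% of its partner at 4.00 h. So I keep partner at its charge P, and mono adduct meets it in a pseudo-first-order step.

| setting | alpha | eta | delta | Thursday's | Wednesday's | Saturday's | Sunday's | Friday's |
|---|---|---|---|---|---|---|---|---|
| solid substrate | 0.050 M | 0.050 M | 0.024 M | 0.012 M | 0.050 M | 0.030 M | 0.050 M | 0.050 M |
| partner | 0.029 M | 0.22 M | 0.15 M | 0.0500 M | 0.250 M | 0.0800 M | 0.100 M | 0.150 M |
| remark | run made earlier | run made earlier | run made earlier |  |  |  |  |  |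
| time |  |  |  | 4.0 h | 4.0 h | 4.0 h | 4.0 h | 4.0 h |

| run | time / h | mono adduct / % | bis adduct / % |
|---|---|---|---|
| alpha | 1.00 | 2.2 | 0.3 |
| alpha | 2.00 | 0 | 0 |
| alpha | 3.00 | 0.7 | 0.4 |
| alpha | 4.00 | 0 | 1.3 |
| eta | 1.00 | 2.1 | 0 |
| eta | 2.00 | 3.5 | 1.7 |
| eta | 3.00 | 3.4 | 2.2 |
| eta | 4.00 | 4.3 | 5.9 |
| delta | 0.500 | 2.7 | 1.7 |
| delta | 1.33 | 2.1 | 0 |
| delta | 2.50 | 4.2 | 0 |
| delta | 4.00 | 8.8 | 6.6 |

(readings scatter by 1 percentage point)

- the flasks by share of mono adduct in all that became mono adduct or bis adduct or tris adduct, highest first, at 4.0 h (Thursday's / Wednesday's / Saturday's / Sunday's / Friday's)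
- the share of mono adduct in all that became mono adduct or bis adduct or tris adduct of the flask you put first, at 4.0 h
- the share of mono adduct in all that became mono adduct or bis adduct or tris adduct of the flask you put last, at 4.0 h

- percentages count the solid substrate that a species holds: one idle adduct counts as two
- mono adduct is meant together with its idle adduct
- solid, in amounts per volume of the solution: solid substrate
- what may be going on: starting material + mono adduct <-> idle adduct; starting material + partner -> mono adduct; partner + mono adduct -> bis adduct; partner + bis adduct -> tris adduct; solid substrate <-> starting material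
- at the start none of the solid substrate is in solution
- what has only dissolved of solid substrate counts as not reacted
- in an amount of mono adduct, one idle adduct counts as one mono adduct

I build the flask one process at a time, and the number I follow is s, the share of mono adduct among mono, bis and tris adducts. With the main step by itself, starting material + partner giving mono adduct, s stands at 100%, the zero of my scale.

Now I add partner + mono adduct giving bis adduct, and I take dissolved starting material as a steady feed. Each mono adduct then decays as it ages, so s = (1 − e^(−u))/u, where u = kPt, t is the time, and k is the burn constant, the rate at which a molar of partner consumes mono adduct per hour.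

Next comes tris adduct. It forms from bis adduct and stays in the same sum, so it does not move s. Idle adduct counts as mono adduct in the readings, and I let its shelter sit inside k. This formula for s has no term for the solid charge.

At the last readings, the eta run has s = 42.2% and the delta run 57.1%, counting mono and bis adducts. Solving for u gives 2.09 and 1.27. Dividing each by its Pt and taking the mean, I read k = 2.25 M⁻¹ h⁻¹, with the scatter of those readings.

My order therefore runs by partner charge. Thursday's, at u = 0.449, comes first with 80.6%. Wednesday's, at u = 2.25, comes last with 39.8%.

The forecast says Thursday's > Saturday's > Sunday's > Friday's > Wednesday's, with 79% and 40%. Its top figure lies below mine, on the ground that “Thursday's small charge may not saturate”.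

The flasks give Thursday's > Saturday's > Sunday's > Friday's > Wednesday's, with 83.8% and 43.9%, so the forecast holds.

    starting material + mono adduct ⇌ idle adduct, settled at all times (K = 23.0 M⁻¹)
    starting material + partner → mono adduct (k = 1.90 M⁻¹ h⁻¹)
    partner + mono adduct → bis adduct (k = 2.70 M⁻¹ h⁻¹)
    partner + bis adduct → tris adduct (k = 0.690 M⁻¹ h⁻¹)
    solid substrate ⇌ starting material, rate k5*(cs5 - [starting material]) while solid is left; crystals form when [starting material] > cs5 (solubility = 8.00 mM, k = 0.500 h⁻¹)

With its solid cut to Thursday's charge, Friday's share stands at 59.7%, against 59.7% as charged. My reckoning lies 3.2 percentage points under Thursday's and 4.1 points under Wednesday's. The neighbour is Wednesday's with partner at 0.062 M: u = 0.557 gives s = 76.7%, and that flask stands at 80.3%, 3.6 points above my figure.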